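**Strategy.** The route rests on disconnecting the O1–C8a aryl ether bond of ring C. The oxygens on C5 and C8 of ring A stand para to each other. Ring A can therefore be raised to a C5,C8-quinone in which unsubstituted C8a is the β-carbon of both the C5 and the C4 carbonyl. Oxidation of a hydroquinone 1,3-diketone then lets the enol oxygen on C2 add to C8a. This one operation closes the pyranone, supplies the fifth oxygen of ring A and leaves O5 and O8 distinguished by chelation. The precursor is a 4-benzyloxy-2,5-dihydroxy-3-methoxyphenyl diketone carrying the benzylated ring B, assembled by a Claisen condensation.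

Key step: step 6

Assumption: 8 is drawn as the diketone. In solution it should be mainly the chelated enol in equilibrium with its cyclic hemiketal, and all forms drain through the open hydroquinone on oxidation. The target has no stereocentre, so no stereocontrol is needed.

Step 1
Reactants: 1 gallacetophenone
Product: 2 1-(4-benzyloxy-2,3-dihydroxyphenyl)ethanone
Conditions: BnBr (1.0 equiv), KHCO3 (1.1 equiv), DMF, 40 °C
Reagents that add atoms: benzyl bromide, BrCc1ccccc1
Why: Williamson etherification under acidity control: only the 4-hydroxyl, para to the acetyl group, is ionised by KHCO3, while the 2-hydroxyl is chelated to the ketone and the 3-hydroxyl is the weakest acid, so one equivalent of BnBr should go to O4.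

Step 2
Reactants: 2 1-(4-benzyloxy-2,3-dihydroxyphenyl)ethanone
Product: 3 1-(4-benzyloxy-2-hydroxy-3-methoxyphenyl)ethanone
Conditions: MeI (1.1 equiv), K2CO3 (1.1 equiv), acetone, reflux
Reagents that add atoms: iodomethane, CI
Why: Williamson etherification in which the chelated 2-hydroxyl stays inert to one equivalent of MeI and mild base, the standard selectivity of o-hydroxyaryl ketones, so only O3 should be methylated.

Step 3
Reactants: 3 1-(4-benzyloxy-2-hydroxy-3-methoxyphenyl)ethanone
Product: 5 1-(4-benzyloxy-2,5-dihydroxy-3-methoxyphenyl)ethanone, via aryl sulfate 4 (not isolated)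
Conditions: K2S2O8 (1.1 equiv), aq KOH, pyridine, 0 °C to rt; HCl to pH 4–5, extract unchanged 3 (Et2O); aqueous layer, 2 M HCl, 70 °C, argon
Reagents that add atoms: potassium peroxodisulfate, [K+].[K+].[O-]S(=O)(=O)OOS(=O)(=O)[O-]
Why: Elbs persulfate oxidation: the phenolate attacks the peroxide oxygen through the free C5 para to O2 (ortho C3 is blocked), sulfate ester 4 resists further oxidation and stays in water while unchanged 3 is recovered, and warm dilute acid then cleaves its S–O bond without touching the benzyl ether.

Step 4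
Reactants: 6 methyl 3-hydroxy-4,5-dimethoxybenzoate
Product: 7 methyl 3-benzyloxy-4,5-dimethoxybenzoate
Conditions: BnBr (1.2 equiv), K2CO3, DMF, 60 °C
Reagents that add atoms: benzyl bromide, BrCc1ccccc1
Why: Williamson etherification of the single free phenol, with the methyl ester inert to K2CO3 in DMF.

Step 5
Reactants: 5 1-(4-benzyloxy-2,5-dihydroxy-3-methoxyphenyl)ethanone; 7 methyl 3-benzyloxy-4,5-dimethoxybenzoate
Product: 8 1-(4-benzyloxy-2,5-dihydroxy-3-methoxyphenyl)-3-(3-benzyloxy-4,5-dimethoxyphenyl)propane-1,3-dione
Conditions: LiN(SiMe3)2 (5 equiv), THF, −78 to −10 °C, argon; 7, −78 °C to rt; AcOH quench, 0 °C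
Reagents that add atoms: none
Why: Crossed Claisen condensation of the lithium polyanion of a polyhydroxyacetophenone with a non-enolisable methyl benzoate, a known route to o-hydroxydibenzoylmethanes: phenoxide acylation by an ester is reversible whereas C-acylation is locked in by deprotonation of the diketone, and the AcOH quench avoids the strong acid that would trigger cyclodehydration.

Step 6
Reactants: 8 1-(4-benzyloxy-2,5-dihydroxy-3-methoxyphenyl)-3-(3-benzyloxy-4,5-dimethoxyphenyl)propane-1,3-dione
Product: 11 7,3'-bis(benzyloxy)-5,8-dihydroxy-6,4',5'-trimethoxyflavone, via acylquinone 9 (not isolated), via flavonequinone 10 (not isolated)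
Conditions: Ag2O (3 equiv), MgSO4, CH2Cl2 (0.01 M), rt, dark, argon; filter (Celite); aq Na2S2O4, CH2Cl2/H2O, rt
Reagents that add atoms: none
Why: Proposed new method: Ag2O dehydrogenates the hydroquinone of 8 to acylquinone 9 (the standard entry to 2-acyl-1,4-benzoquinones), whose C4a=C8a double bond is polarised by the C5 and C4 carbonyls together, so the oxygen on C2 of the enolised side chain adds to the hydrogen-bearing C8a, either as an oxa-Michael addition or as the equivalent oxa-6π closure of the O=C2–C3=C4–C4a=C8a array, and loss of the C8a proton rearomatises ring A to 11. The closest known reaction types are xanthone formation from hydroxylated benzophenones by attack of a tethered phenol oxygen on a quinone made in situ, the addition of heteronucleophiles next to the acyl group of 2-acylbenzoquinones, and the base-induced O-arylation of 1-(2-haloaryl)-1,3-diketones to flavones, whereas closure of an enolised 1,3-diketone onto a quinone is unproven. Ring C closes 6-endo-trig through O1, C2, C3, C4, C4a and C8a, carbon C3 could reach C8a or C5 only through a four-membered ring, and no stereocentre is formed. Since 9 is a stronger oxidant than the ring-closed quinone, it would re-oxidise 11 as it forms and stall the reaction near half conversion with one equivalent of oxidant, so an excess of Ag2O drives all material to the single quinone 10, a stable and reducible quinone type, and Na2S2O4 returns 11. The selectivity needed is closure through the chain oxygen instead of cyclodehydration through O5, secured because O5 is a quinone carbonyl as soon as oxidation has occurred and no acid is present, while high dilution and MgSO4 hold back C-alkylation by the diketone carbon of a second molecule and addition of the water released.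

Step 7
Reactants: 11 7,3'-bis(benzyloxy)-5,8-dihydroxy-6,4',5'-trimethoxyflavone
Product: 12 7,3'-bis(benzyloxy)-5-hydroxy-6,8,4',5'-tetramethoxyflavone
Conditions: MeI (1.1 equiv), K2CO3 (1.1 equiv), acetone, rt to 40 °C, argon
Reagents that add atoms: iodomethane, CI
Why: Williamson etherification under chelation control, the standard partial methylation of 5,8-dihydroxyflavones: the 5-hydroxyl is held in a hydrogen bond to the C4 carbonyl, so one equivalent of MeI should alkylate only the 8-phenoxide, and argon keeps the hydroquinone from air oxidation.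

Step 8
Reactants: 12 7,3'-bis(benzyloxy)-5-hydroxy-6,8,4',5'-tetramethoxyflavone
Product: 13 scaposin
Conditions: H2 (1 atm), Pd/C (10 wt%), EtOAc/MeOH, rt
Reagents that add atoms: none
Why: Catalytic hydrogenolysis of the two aryl benzyl ethers, which at one atmosphere and room temperature is routinely faster than reduction of the flavone C2=C3 bond, frees O7 and O3' and should give the achiral target.

**Compound list**

1 | gallacetophenone, 1-(2,3,4-trihydroxyphenyl)ethanone | CC(=O)c1ccc(O)c(O)c1O | starting material
2 | 1-(4-benzyloxy-2,3-dihydroxyphenyl)ethanone | CC(=O)c1ccc(OCc2ccccc2)c(O)c1O | intermediate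
3 | 1-(4-benzyloxy-2-hydroxy-3-methoxyphenyl)ethanone | CC(=O)c1ccc(OCc2ccccc2)c(OC)c1O | intermediate
4 | potassium 5-acetyl-2-benzyloxy-4-hydroxy-3-methoxyphenyl sulfate | CC(=O)c1cc(OS(=O)(=O)[O-])c(OCc2ccccc2)c(OC)c1O.[K+] | intermediate
5 | 1-(4-benzyloxy-2,5-dihydroxy-3-methoxyphenyl)ethanone | CC(=O)c1cc(O)c(OCc2ccccc2)c(OC)c1O | intermediate
6 | methyl 3-hydroxy-4,5-dimethoxybenzoate | COC(=O)c1cc(O)c(OC)c(OC)c1 | starting material
7 | methyl 3-benzyloxy-4,5-dimethoxybenzoate | COC(=O)c1cc(OCc2ccccc2)c(OC)c(OC)c1 | intermediate
8 | 1-(4-benzyloxy-2,5-dihydroxy-3-methoxyphenyl)-3-(3-benzyloxy-4,5-dimethoxyphenyl)propane-1,3-dione | COc1c(O)c(C(=O)CC(=O)c2cc(OCc3ccccc3)c(OC)c(OC)c2)cc(O)c1OCc1ccccc1 | intermediate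
9 | 2-[3-(3-benzyloxy-4,5-dimethoxyphenyl)-3-oxopropanoyl]-5-benzyloxy-6-methoxy-1,4-benzoquinone | COC1=C(OCc2ccccc2)C(=O)C=C(C(=O)CC(=O)c2cc(OCc3ccccc3)c(OC)c(OC)c2)C1=O | intermediate
10 | 7-benzyloxy-2-(3-benzyloxy-4,5-dimethoxyphenyl)-6-methoxychromene-4,5,8-trione | COC1=C(OCc2ccccc2)C(=O)C2=C(C1=O)C(=O)C=C(c1cc(OCc3ccccc3)c(OC)c(OC)c1)O2 | intermediate
11 | 7,3'-bis(benzyloxy)-5,8-dihydroxy-6,4',5'-trimethoxyflavone | COc1cc(-c2cc(=O)c3c(O)c(OC)c(OCc4ccccc4)c(O)c3o2)cc(OCc2ccccc2)c1OC | intermediate
12 | 7,3'-bis(benzyloxy)-5-hydroxy-6,8,4',5'-tetramethoxyflavone | COc1cc(-c2cc(=O)c3c(O)c(OC)c(OCc4ccccc4)c(OC)c3o2)cc(OCc2ccccc2)c1OC | intermediate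
13 | scaposin, 5,7,3'-trihydroxy-6,8,4',5'-tetramethoxyflavone (achiral) | COc1cc(-c2cc(=O)c3c(O)c(OC)c(O)c(OC)c3o2)cc(O)c1OC | target

**Totals.** The route has 8 steps in total. The longest linear sequence is 7 steps (1, 2, 3, 5, 6, 7, 8).

**Steps most likely to fail**

**Step 6.**
- What may go wrong: the closure may lose the race. The very electrophilic acylquinone can be alkylated at C8a by the diketone carbon of a second molecule. It can also be hydrated by the water that the oxidation releases, or decay before the side chain turns out of its chelated enol geometry.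
- The fallback forms the same O1–C8a bond by known chemistry, with an aryl bromide in place of the quinone. It sets out from 5 and comes back at 12, so 8 to 11 and step 7 are bypassed.
- Methylation of the unchelated 5-hydroxyl of 5 (MeI, K2CO3, acetone) should give 1-(4-benzyloxy-2-hydroxy-3,5-dimethoxyphenyl)ethanone F1.
- NBS in dry MeCN should brominate the only free ring position, as in the bromination of 3,4,5-trialkoxyaryl carbonyl compounds ortho to the carbonyl. This should give 1-(4-benzyloxy-2-bromo-6-hydroxy-3,5-dimethoxyphenyl)ethanone F2.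
- Claisen condensation with 7 (LiN(SiMe3)2, THF) should give 1-(4-benzyloxy-2-bromo-6-hydroxy-3,5-dimethoxyphenyl)-3-(3-benzyloxy-4,5-dimethoxyphenyl)propane-1,3-dione F3.
- The known Ullmann-type intramolecular O-arylation of 1-(2-haloaryl)-1,3-diketones (CuI, 1,10-phenanthroline, K2CO3, DMF, 100 °C) should then close ring C to 12.

**Step 3.**
- What may go wrong: low conversion, further oxidation of the electron-rich phenolate by persulfate, and partial loss of the benzyl ether during acid hydrolysis of the sulfate ester.
- The fallback replaces C–H oxidation by halogenation and metal-catalysed hydroxylation. It sets out from 3 and comes back at 5.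
- NBS in MeCN should brominate para to the phenol, at the only strongly activated free site, to give 1-(4-benzyloxy-5-bromo-2-hydroxy-3-methoxyphenyl)ethanone F4.
- Copper-catalysed hydroxylation of the aryl bromide (CuI, 8-hydroxyquinoline, KOH, DMSO/H2O, 100 °C, argon, acidic work-up) should then give 5.

**Step 5.**
- What may go wrong: air oxidation of the trilithiated hydroquinone and sluggish attack on an electron-rich ester, which would leave acylation incomplete.
- The fallback uses intramolecular acyl transfer. It sets out from 7 and 5 and comes back at 8.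
- Saponification of 7 (LiOH, THF/H2O) should give 3-benzyloxy-4,5-dimethoxybenzoic acid F5.
- SOCl2 with catalytic DMF in toluene should give 3-benzyloxy-4,5-dimethoxybenzoyl chloride F6.
- Two equivalents of F6 with 5 in pyridine should give 2-acetyl-5-benzyloxy-6-methoxy-1,4-phenylene bis(3-benzyloxy-4,5-dimethoxybenzoate) F7.
- Baker–Venkataraman rearrangement (KOH, pyridine, 50 °C) should move the aroyl group ortho to the acetyl group onto carbon. The product should be 5-[3-(3-benzyloxy-4,5-dimethoxyphenyl)-3-oxopropanoyl]-2-benzyloxy-4-hydroxy-3-methoxyphenyl 3-benzyloxy-4,5-dimethoxybenzoate F8.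
- Methanolysis of the remaining aryl ester (K2CO3, MeOH, rt, argon) should give 8 and return 7 for reuse.

**Further compounds**

F1 | step 6 | 1-(4-benzyloxy-2-hydroxy-3,5-dimethoxyphenyl)ethanone | CC(=O)c1cc(OC)c(OCc2ccccc2)c(OC)c1O
F2 | step 6 | 1-(4-benzyloxy-2-bromo-6-hydroxy-3,5-dimethoxyphenyl)ethanone | CC(=O)c1c(Br)c(OC)c(OCc2ccccc2)c(OC)c1O
F3 | step 6 | 1-(4-benzyloxy-2-bromo-6-hydroxy-3,5-dimethoxyphenyl)-3-(3-benzyloxy-4,5-dimethoxyphenyl)propane-1,3-dione | COc1c(O)c(C(=O)CC(=O)c2cc(OCc3ccccc3)c(OC)c(OC)c2)c(Br)c(OC)c1OCc1ccccc1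
F4 | step 3 | 1-(4-benzyloxy-5-bromo-2-hydroxy-3-methoxyphenyl)ethanone | CC(=O)c1cc(Br)c(OCc2ccccc2)c(OC)c1O
F5 | step 5 | 3-benzyloxy-4,5-dimethoxybenzoic acid | OC(=O)c1cc(OCc2ccccc2)c(OC)c(OC)c1
F6 | step 5 | 3-benzyloxy-4,5-dimethoxybenzoyl chloride | ClC(=O)c1cc(OCc2ccccc2)c(OC)c(OC)c1
F7 | step 5 | 2-acetyl-5-benzyloxy-6-methoxy-1,4-phenylene bis(3-benzyloxy-4,5-dimethoxybenzoate) | CC(=O)c1cc(OC(=O)c2cc(OCc3ccccc3)c(OC)c(OC)c2)c(OCc2ccccc2)c(OC)c1OC(=O)c1cc(OCc2ccccc2)c(OC)c(OC)c1
F8 | step 5 | 5-[3-(3-benzyloxy-4,5-dimethoxyphenyl)-3-oxopropanoyl]-2-benzyloxy-4-hydroxy-3-methoxyphenyl 3-benzyloxy-4,5-dimethoxybenzoate | COc1c(O)c(C(=O)CC(=O)c2cc(OCc3ccccc3)c(OC)c(OC)c2)cc(OC(=O)c2cc(OCc3ccccc3)c(OC)c(OC)c2)c1OCc1ccccc1
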